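(The readings were computed from invented constants; noise was put on by code.)

The midnight run is our start: by 50.0 min its substrate reads 2 %, yet open intermediate stands at 24 % and is still 26 % at 240 min.

| setting | midnight | dawn | delta | zeta | theta | alpha |
|---|---|---|---|---|---|---|
| substrate | 0.10 M | 0.10 M | 0.10 M | 0.10 M | 0.10 M | 0.10 M |
| partner | 0.14 M | 0.22 M | 0.100 M | 0.100 M | 0.100 M | 0.100 M |
| temperature | 35 °C | 78 °C | 115 °C | 90 °C | 65 °C | 40 °C |
| remark | run made earlier | run made earlier |  |  |  |  |
| time |  |  | 6.0 min | 6.0 min | 6.0 min | 6.0 min |

| run | time / min | open intermediate / % | target / % | substrate / % |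
|---|---|---|---|---|
| midnight | 50.0 | 24 | 68 | 2 |
| midnight | 120 | 27 | 66 | 0 |
| midnight | 150 | 28 | 66 | 0 |
| midnight | 240 | 26 | 67 | 0 |
| dawn | 2.50 | 1 | 94 | 0 |
| dawn | 4.00 | 4 | 97 | 1 |
| dawn | 8.00 | 0 | 97 | 0 |
| dawn | 15.0 | 2 | 94 | 0 |
| dawn | 30.0 | 2 | 93 | 0 |

(each reading ± 1.5 percentage points)



* the best flask by amount of open intermediate, in percent of the substrate charged; "all alike" if 1.5 percentage points covers them all (delta / zeta / theta / alpha / all alike)
* amount of open intermediate at the end, in percent of the substrate charged, delta
* amount of open intermediate at the end, in percent of the substrate charged, zeta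
* amount of open intermediate at the end, in percent of the substrate charged, theta
* amount of open intermediate at the end, in percent of the substrate charged, alpha

We climb from the fastest event to the slowest.

1. Substrate goes first. Dawn reads 0 % of it at 2.50 min. Delta and zeta are hotter than dawn and run for 6.0 min. Alpha, at 40 °C, gets less time than midnight's first reading, so its conversion is our weakest assumption.

2. Then target stops in midnight. Midnight's target reads 68 % at 50.0 min and 67 % at 240 min, a drift of −1 percentage point against a scatter of 1.5 points.

3. Open intermediate then stays in midnight. Midnight had 1.40 equivalents of partner and still stopped short. Our working assumption is that partner is the limiting reagent, and that less of it reaches target than was charged. At midnight's last reading, target per partner charged reads 0.479, with the scatter of that reading. We call this the partner yield.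

4. Check it on dawn. That yield allows target of 105 % of the substrate, above the charge, so little open intermediate should remain in dawn. Dawn reads 2 %. Dawn's target reads 93 %, near the substrate charge, so dawn says little on whether heat changes the yield.

5. Our estimate follows. With 0.100 M of partner, we expect target near 47.9 %. Counting the rest of the substrate as open intermediate, we expect 52.1 % of that, alike in the four flasks.

The forecast says 1 % for delta, 1.5 % for zeta, 6 % for theta and 11 % for alpha, with alpha best, holding that “the open share falls steeply with heat”. Our figure is far above these.

The flasks give 21.5 % for delta, 24.5 % for zeta, 29.2 % for theta and 34.5 % for alpha, so alpha is best.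

    substrate → open intermediate (k = 0.0130 s⁻¹, Ea = 94.0 kJ mol⁻¹)
    partner → second intermediate (k = 0.0220 s⁻¹, Ea = 80.0 kJ mol⁻¹)
    open intermediate + second intermediate → target (k = 7.40 M⁻¹ s⁻¹, Ea = 55.0 kJ mol⁻¹)
    2 second intermediate → homo product (k = 6.40 M⁻¹ s⁻¹, Ea = 46.0 kJ mol⁻¹)
    substrate + second intermediate → side product (k = 0.130 M⁻¹ s⁻¹, Ea = 50.0 kJ mol⁻¹)
    (constants at 40 °C)

Partner yield in these flasks is 0.606 in alpha and 0.779 in delta, both above midnight's reading of 0.479. Delta ends with 0 % of its partner and 0 % of its substrate. A neighbour like delta, with 0.025 M of partner, reckons at midnight's yield to 12.0 % target and 88.0 % open intermediate. That neighbour gives 23.7 % target, a partner yield of 0.948, and 76.2 % open intermediate.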